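**Strategy.** Everything rests on making the hexasubstituted central ring C from open-chain parts. Its six carbons are split into a four-carbon, 1,3-dioxygenated diene unit that already carries both benzylic CH2 arms leading to rings B and D, and a two-carbon alkyne unit that carries the third ring oxygen (as OEt) and the butanoyl group. One cycloaddition–aromatisation between a 1-methoxy-1,3-bis(trimethylsilyloxy)diene bearing two 2,4,6-trimethoxybenzyl groups and 1-ethoxyhex-1-yn-3-one should form two C–C bonds and ring C, the alternating O/C pattern being fixed by polarity. The diene derives from self-condensation of a single arylpropanoate; butanoylation, ether cleavage and two methylene bridgings then add rings A and E.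

Key step: step 7

Remarks on the chemistry:
- Assumption: N-methoxy-N-methylbutanamide 10 is taken as a catalogue compound.
- In 15 the ethoxy group is ortho to the butanoyl group, so the correct locants are 2-ethoxy-4,6-dihydroxy; this follows from the bond between diene C-4 and the ethoxy-bearing alkyne carbon.
- The stereocentre of 5, the two sp3 centres of 14 and the double-bond geometries of 3, 6, 7 and 8 reach no later compound; the target has no stereocentre and is drawn as the enol tautomer of its given structure.
- Salt forms of a product that are only neutralised on work-up (enolates, phenolates, aluminium or boron aryloxides) are not numbered separately.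

Step 1
Reactants: 1 2,4,6-trimethoxybenzaldehyde; 2 methyl (triphenylphosphoranylidene)acetate
Product: 3 methyl (E)-3-(2,4,6-trimethoxyphenyl)prop-2-enoate
Conditions: PhMe, 110 °C, 24 h
Reagents that add atoms: none
Why: Wittig olefination with a stabilised ylide converts the non-enolisable aldehyde into the cinnamate, whose geometry is irrelevant because the alkene is hydrogenated next.

Step 2
Reactants: 3 methyl (E)-3-(2,4,6-trimethoxyphenyl)prop-2-enoate
Product: 4 methyl 3-(2,4,6-trimethoxyphenyl)propanoate
Conditions: H2 (1 atm), 10% Pd/C, EtOAc, rt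
Reagents that add atoms: none
Why: Heterogeneous catalytic hydrogenation saturates the conjugated C=C and leaves the ester and the aryl methyl ethers untouched.

Step 3
Reactants: 4 methyl 3-(2,4,6-trimethoxyphenyl)propanoate (two molecules)
Product: 5 methyl 3-oxo-2-(2,4,6-trimethoxybenzyl)-5-(2,4,6-trimethoxyphenyl)pentanoate (racemic)
Conditions: NaH (0.6 equiv per ester), MeOH (cat.), PhMe, 90 °C; 1 M HCl
Reagents that add atoms: none
Why: Claisen self-condensation lets the enolate of one ester acylate a second molecule, so a single ester supplies both arylmethyl arms at C-2 and C-5 of the β-keto ester, the equilibrium being pulled by deprotonation of the product at C-2 (this stereocentre forms racemic and is erased in step 4).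

Step 4
Reactants: 5 methyl 3-oxo-2-(2,4,6-trimethoxybenzyl)-5-(2,4,6-trimethoxyphenyl)pentanoate
Product: 6 methyl (Z)-3-(trimethylsilyloxy)-2-(2,4,6-trimethoxybenzyl)-5-(2,4,6-trimethoxyphenyl)pent-2-enoate
Conditions: TMSCl (1.5 equiv), Et3N (1.6 equiv), PhMe, rt, 72 h; filtration under Ar
Reagents that add atoms: chlorotrimethylsilane (TMSCl), C[Si](C)(C)Cl
Why: Amine-mediated O-silylation of the enolised β-keto ester (silyl enol ether formation) is standard for 2-alkylated acetoacetates, and the enol ether geometry is lost when this bond becomes the diene single bond.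

Step 5
Reactants: 6 methyl (Z)-3-(trimethylsilyloxy)-2-(2,4,6-trimethoxybenzyl)-5-(2,4,6-trimethoxyphenyl)pent-2-enoate
Product: 8 (1Z,3Z)-1-methoxy-1,3-bis(trimethylsilyloxy)-2-(2,4,6-trimethoxybenzyl)-5-(2,4,6-trimethoxyphenyl)penta-1,3-diene, via lithium dienolate 7 (not isolated)
Conditions: LiN(iPr)2 (1.3 equiv), THF, −78 °C, 1 h; then TMSCl (1.5 equiv), −78 °C → rt; hexane, filtration under Ar, used crude
Reagents that add atoms: chlorotrimethylsilane (TMSCl), C[Si](C)(C)Cl
Why: γ-Deprotonation of the 3-silyloxy enoate at C-4 (vinylogous ester enolate formation; the CH2 on C-2 is cross-conjugated and not acidified by the ester) followed by O-silylation is the established way to 1-alkoxy-1,3-bis(silyloxy)dienes.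

Step 6
Reactants: 9 ethoxyacetylene; 10 N-methoxy-N-methylbutanamide
Product: 13 1-ethoxyhex-1-yn-3-one, via lithium ethoxyacetylide 11 (not isolated), via lithium hemiaminal adduct 12 (not isolated)
Conditions: n-BuLi (1.05 equiv), THF, −78 °C; then 10, −78 → −40 °C; AcOH (2 equiv), −78 °C; cold aqueous wash, used promptly
Reagents that add atoms: none
Why: Weinreb ketone synthesis: the acetylide adds once to the N-methoxy-N-methylamide to give a chelated tetrahedral adduct that releases the ynone only on the cold acetic acid quench, which also protonates the liberated amine before it can add to the alkoxy ynone.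

Step 7
Reactants: 8 (1Z,3Z)-1-methoxy-1,3-bis(trimethylsilyloxy)-2-(2,4,6-trimethoxybenzyl)-5-(2,4,6-trimethoxyphenyl)penta-1,3-diene; 13 1-ethoxyhex-1-yn-3-one (1.5 equiv)
Product: 15 1-[2-ethoxy-4,6-dihydroxy-3,5-bis(2,4,6-trimethoxybenzyl)phenyl]butan-1-one, via cyclohexadiene cycloadduct 14 (not isolated)
Conditions: PhMe (1 M), 70 °C, Ar, sealed tube, 24–48 h; then 1 M HCl, THF, 0 °C → rt
Reagents that add atoms: none
Why: Proposed new method: C-4 of diene 8, the silyl enol ether terminus and its most nucleophilic carbon, should add to the ethoxy-bearing alkyne carbon of 13 (the electrophilic β-position of a push–pull ynone), and the allenolate-type carbon next to the butanoyl group should then close onto the ketene-acetal carbon C-1, i.e. a highly asynchronous normal-electron-demand Diels–Alder reaction or, at the stepwise limit, a Mukaiyama–Michael addition followed by Claisen-type closure giving the same bonds. The nearest known reaction type is the cycloaddition–aromatisation of 1-alkoxy-1,3-bis(silyloxy)buta-1,3-dienes with alkynones and alkynoates to resorcinols; untested here are a diene substituted at both C-2 and C-4 and a donor-substituted ynone. Ring C is closed as a six-membered carbocycle in the [4+2] mode from a four-carbon and a two-carbon unit, first as 1,4-cyclohexadiene 14, whose mixed methyl silyl ketal carbon sits across the ring from the sp3 C–H, so that dilute acid removes methanol and both silyl groups and the ring aromatises. No stereocentre remains, because the two sp3 centres of 14 are destroyed on aromatisation. The step needs regioselectivity (butanoyl carbon between the ketal-derived C–OH and the C–OEt carbon) and ring closure faster than loss of ethoxide from the first adduct; the former is secured by the matched polarisation of the two partners, the latter by Lewis-acid-free thermal conditions in a non-polar solvent, by the 2-benzyl group (which rules out aromatisation after a [3+3] closure at C-2) and by staying below the temperature at which ethoxyalkynes lose ethylene.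

Step 8
Reactants: 15 1-[2-ethoxy-4,6-dihydroxy-3,5-bis(2,4,6-trimethoxybenzyl)phenyl]butan-1-one; 16 butanoyl chloride (2.3 equiv)
Product: 17 1-[3,5-bis(3-butanoyl-2,4,6-trimethoxybenzyl)-2-ethoxy-4,6-dihydroxyphenyl]butan-1-one
Conditions: AlCl3 (5 equiv), CH2Cl2, −20 → 0 °C; 1 M HCl
Reagents that add atoms: none
Why: Friedel–Crafts acylation takes place once on each 2,4,6-trimethoxyphenyl ring, since its two free carbons are equivalent, the first acyl group deactivates the ring against a second and ring C has no free carbon; chelation-assisted loss of a methyl group ortho to a new ketone would be harmless because step 9 removes all of them.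

Step 9
Reactants: 17 1-[3,5-bis(3-butanoyl-2,4,6-trimethoxybenzyl)-2-ethoxy-4,6-dihydroxyphenyl]butan-1-one
Product: 18 1-[3,5-bis(3-butanoyl-2,4,6-trihydroxybenzyl)-2,4,6-trihydroxyphenyl]butan-1-one
Conditions: BBr3 (14 equiv), CH2Cl2, −78 °C → rt, 16 h; H2O, 0 °C
Reagents that add atoms: none
Why: Lewis-acid dealkylation of aryl alkyl ethers with BBr3 cleaves the six methyl ethers and the ethyl ether, those ortho to a carbonyl fastest through chelation, while aryl ketones and diarylmethane links are not attacked by the reagent.

Step 10
Reactants: 19 phloroglucinol; 16 butanoyl chloride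
Product: 20 1-(2,4,6-trihydroxyphenyl)butan-1-one
Conditions: AlCl3 (3.5 equiv), PhNO2–CH2Cl2, rt → 45 °C; ice, HCl
Reagents that add atoms: none
Why: Friedel–Crafts C-acylation of phloroglucinol (any O-acyl intermediate undergoes Fries rearrangement under AlCl3) stops after one acyl group because the ketone deactivates the ring.

Step 11
Reactants: 20 1-(2,4,6-trihydroxyphenyl)butan-1-one
Product: 21 2-butanoyl-3,5-dihydroxy-4,4-dimethylcyclohexa-2,5-dien-1-one (butyrylfilicinic acid)
Conditions: NaOMe (3 equiv), MeI (2.1 equiv), MeOH, 0 °C → rt; 1 M HCl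
Reagents that add atoms: iodomethane (MeI), CI
Why: Base-mediated dearomatising C-methylation puts two methyl groups on the same ring carbon of the phenolate to give the gem-dimethyl cyclohexadienone, the established entry to acylfilicinic acids, with over-methylation limited by the amount of iodomethane.

Step 12
Reactants: 21 2-butanoyl-3,5-dihydroxy-4,4-dimethylcyclohexa-2,5-dien-1-one; 22 bis(dimethylamino)methane (1.05 equiv)
Product: 23 2-butanoyl-6-[(dimethylamino)methyl]-3,5-dihydroxy-4,4-dimethylcyclohexa-2,5-dien-1-one
Conditions: CH2Cl2, 0 °C → rt, 1 h; evaporation, used crude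
Reagents that add atoms: none
Why: Mannich reaction: the acidic enol protonates the aminal to release the dimethylmethyleneiminium ion, which is captured by the only nucleophilic ring carbon C-6, and the absence of free formaldehyde suppresses methylene-bis coupling of two dienone rings.

Step 13
Reactants: 18 1-[3,5-bis(3-butanoyl-2,4,6-trihydroxybenzyl)-2,4,6-trihydroxyphenyl]butan-1-one; 23 2-butanoyl-6-[(dimethylamino)methyl]-3,5-dihydroxy-4,4-dimethylcyclohexa-2,5-dien-1-one (2.4 equiv)
Product: 24 target CNP0188003.0
Conditions: AcOH (6 equiv), 1,4-dioxane (degassed), 60 °C, Ar; dilute HCl work-up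
Reagents that add atoms: none
Why: Alkylation with a Mannich base by elimination–addition: in the buffered medium 23 loses dimethylamine and the resulting exocyclic enone is captured by the single free, doubly ortho-hydroxylated carbon of ring B and of ring D (Friedel–Crafts-type conjugate addition), giving both methylene bridges and no stereocentre.

**Compound list**

1 | 2,4,6-trimethoxybenzaldehyde | COc1cc(OC)c(C=O)c(OC)c1 | starting material
2 | methyl (triphenylphosphoranylidene)acetate | COC(=O)C=P(c1ccccc1)(c1ccccc1)c1ccccc1 | starting material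
3 | methyl (E)-3-(2,4,6-trimethoxyphenyl)prop-2-enoate | COC(=O)/C=C/c1c(OC)cc(OC)cc1OC | intermediate
4 | methyl 3-(2,4,6-trimethoxyphenyl)propanoate | COC(=O)CCc1c(OC)cc(OC)cc1OC | intermediate
5 | methyl 3-oxo-2-(2,4,6-trimethoxybenzyl)-5-(2,4,6-trimethoxyphenyl)pentanoate (racemic) | COC(=O)C(Cc1c(OC)cc(OC)cc1OC)C(=O)CCc1c(OC)cc(OC)cc1OC | intermediate
6 | methyl (Z)-3-(trimethylsilyloxy)-2-(2,4,6-trimethoxybenzyl)-5-(2,4,6-trimethoxyphenyl)pent-2-enoate | COC(=O)/C(Cc1c(OC)cc(OC)cc1OC)=C(\O[Si](C)(C)C)CCc1c(OC)cc(OC)cc1OC | intermediate
7 | lithium (1E,3Z)-1-methoxy-3-(trimethylsilyloxy)-2-(2,4,6-trimethoxybenzyl)-5-(2,4,6-trimethoxyphenyl)penta-1,3-dien-1-olate (same spatial arrangement as 8) | CO/C(O[Li])=C(Cc1c(OC)cc(OC)cc1OC)/C(O[Si](C)(C)C)=C/Cc1c(OC)cc(OC)cc1OC | intermediate (not isolated)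
8 | (1Z,3Z)-1-methoxy-1,3-bis(trimethylsilyloxy)-2-(2,4,6-trimethoxybenzyl)-5-(2,4,6-trimethoxyphenyl)penta-1,3-diene | CO/C(O[Si](C)(C)C)=C(Cc1c(OC)cc(OC)cc1OC)/C(O[Si](C)(C)C)=C/Cc1c(OC)cc(OC)cc1OC | intermediate
9 | ethoxyacetylene (ethoxyethyne) | C#COCC | starting material
10 | N-methoxy-N-methylbutanamide | CCCC(=O)N(C)OC | starting material
11 | lithium ethoxyacetylide | [Li]C#COCC | intermediate (not isolated)
12 | lithium 1-ethoxy-3-[methoxy(methyl)amino]hex-1-yn-3-olate | CCCC(O[Li])(C#COCC)N(C)OC | intermediate (not isolated)
13 | 1-ethoxyhex-1-yn-3-one | CCOC#CC(=O)CCC | intermediate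
14 | 1-[2-ethoxy-6-methoxy-3,5-bis(2,4,6-trimethoxybenzyl)-4,6-bis(trimethylsilyloxy)cyclohexa-1,4-dien-1-yl]butan-1-one (mixture of diastereomers) | CCCC(=O)C1=C(OCC)C(Cc2c(OC)cc(OC)cc2OC)C(O[Si](C)(C)C)=C(Cc2c(OC)cc(OC)cc2OC)C1(OC)O[Si](C)(C)C | intermediate (not isolated)
15 | 1-[2-ethoxy-4,6-dihydroxy-3,5-bis(2,4,6-trimethoxybenzyl)phenyl]butan-1-one | CCCC(=O)c1c(O)c(Cc2c(OC)cc(OC)cc2OC)c(O)c(Cc2c(OC)cc(OC)cc2OC)c1OCC | intermediate
16 | butanoyl chloride (butyryl chloride) | CCCC(=O)Cl | starting material
17 | 1-[3,5-bis(3-butanoyl-2,4,6-trimethoxybenzyl)-2-ethoxy-4,6-dihydroxyphenyl]butan-1-one | CCCC(=O)c1c(O)c(Cc2c(OC)cc(OC)c(C(=O)CCC)c2OC)c(O)c(Cc2c(OC)cc(OC)c(C(=O)CCC)c2OC)c1OCC | intermediate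
18 | 1-[3,5-bis(3-butanoyl-2,4,6-trihydroxybenzyl)-2,4,6-trihydroxyphenyl]butan-1-one | CCCC(=O)c1c(O)c(Cc2c(O)cc(O)c(C(=O)CCC)c2O)c(O)c(Cc2c(O)cc(O)c(C(=O)CCC)c2O)c1O | intermediate
19 | phloroglucinol (benzene-1,3,5-triol) | Oc1cc(O)cc(O)c1 | starting material
20 | 1-(2,4,6-trihydroxyphenyl)butan-1-one | CCCC(=O)c1c(O)cc(O)cc1O | intermediate
21 | 2-butanoyl-3,5-dihydroxy-4,4-dimethylcyclohexa-2,5-dien-1-one | CCCC(=O)C1=C(O)C(C)(C)C(O)=CC1=O | intermediate
22 | bis(dimethylamino)methane | CN(C)CN(C)C | starting material
23 | 2-butanoyl-6-[(dimethylamino)methyl]-3,5-dihydroxy-4,4-dimethylcyclohexa-2,5-dien-1-one | CCCC(=O)C1=C(O)C(C)(C)C(O)=C(CN(C)C)C1=O | intermediate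
24 | CNP0188003.0: chain A–CH2–B–CH2–C–CH2–D–CH2–E, rings A and E being 5-butanoyl-2,4-dihydroxy-3,3-dimethyl-6-oxocyclohexa-1,4-dien-1-yl units and rings B, C and D being 5-butanoyl-2,4,6-trihydroxy-1,3-phenylene units | CCCC(=O)C1=C(O)C(C)(C)C(O)=C(Cc2c(O)c(Cc3c(O)c(Cc4c(O)c(CC5=C(O)C(C)(C)C(O)=C(C(=O)CCC)C5=O)c(O)c(C(=O)CCC)c4O)c(O)c(C(=O)CCC)c3O)c(O)c(C(=O)CCC)c2O)C1=O | target

**Totals.** 13 steps in all; longest linear sequence 9 steps (steps 1, 2, 3, 4, 5, 7, 8, 9, 13).

**Steps most likely to fail**

First, step 7 (the proposed new method). The donor-substituted alkyne may react too slowly with the hindered diene below the temperature at which the ethoxyalkyne fragments. The diene may be protodesilylated back to 5. The first adduct may expel ethoxide instead of closing the ring. The fallback uses known chemistry only, sets out from 20 (with 22) and comes back at 18, so that 15 and 17 are bypassed. Two-fold Mannich reaction of 20 with 22 (2.2 equiv, CH2Cl2, rt) at both free ring carbons should give 1-{3,5-bis[(dimethylamino)methyl]-2,4,6-trihydroxyphenyl}butan-1-one F1. Heating F1 with a large, recoverable excess of 20 in dioxane–AcOH should transfer both CH2 groups to one free ring carbon of two molecules of 20 by amine elimination and conjugate addition (alkylation of phenols with phenolic Mannich bases), giving 18.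

Second, step 13. Heat or amine may induce exchange of the methylene bridges by retro-addition and re-addition, the dienone unit may couple with itself, or the second bridging may stall. The fallback reverses the roles of the partners, sets out from 18 and comes back at 24. Aminomethylation of the free carbon of rings B and D of 18 with 22 should give 1-[3,5-bis({3-butanoyl-5-[(dimethylamino)methyl]-2,4,6-trihydroxyphenyl}methyl)-2,4,6-trihydroxyphenyl]butan-1-one F2. F2 is then heated with an excess of the more acidic and cheaper carbon nucleophile 21 in dioxane–AcOH, so that each electrophilic centre generated on the valuable trimer is intercepted by 21 and not by another trimer.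

Third, step 8. The two ring C hydroxyls may be O-acylated in competition with C-acylation, or the acid may cleave or shift the electron-rich benzyl groups. An aryl butanoate, if formed, can be returned to the phenol by brief K2CO3/MeOH treatment. The fallback changes the order of events, sets out from 15 and comes back at 18. All seven ethers are cleaved first with BBr3 to give 1-[2,4,6-trihydroxy-3,5-bis(2,4,6-trihydroxybenzyl)phenyl]butan-1-one F3. The two outer phloroglucinol rings of F3 are then butanoylated once each with 16 and AlCl3 in PhNO2–CH2Cl2 as in step 10; there an O-acyl group is not a dead end because each outer ring has a free carbon for Fries migration, and the first ketone deactivates its ring.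

**Further compounds**

F1 | step 7 | 1-{3,5-bis[(dimethylamino)methyl]-2,4,6-trihydroxyphenyl}butan-1-one | CCCC(=O)c1c(O)c(CN(C)C)c(O)c(CN(C)C)c1O
F2 | step 13 | 1-[3,5-bis({3-butanoyl-5-[(dimethylamino)methyl]-2,4,6-trihydroxyphenyl}methyl)-2,4,6-trihydroxyphenyl]butan-1-one | CCCC(=O)c1c(O)c(Cc2c(O)c(CN(C)C)c(O)c(C(=O)CCC)c2O)c(O)c(Cc2c(O)c(CN(C)C)c(O)c(C(=O)CCC)c2O)c1O
F3 | step 8 | 1-[2,4,6-trihydroxy-3,5-bis(2,4,6-trihydroxybenzyl)phenyl]butan-1-one | CCCC(=O)c1c(O)c(Cc2c(O)cc(O)cc2O)c(O)c(Cc2c(O)cc(O)cc2O)c1O
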